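**Retrosynthetic overview**
- The target is opened at its two enol OH groups: it comes from 3-hexadecyl-2,5-dimethoxy-1,4-benzoquinone by hydrolysis of the two vinylogous methyl esters (last step).
- Key disconnection: the ring C3–chain C1' bond, made by a new radical-chain C–H alkylation of 2,5-dimethoxy-1,4-benzoquinone with B-hexadecylcatecholborane, followed by re-oxidation in the same flask.
- The borane comes from anti-Markovnikov hydroboration of 1-hexadecene; the dimethoxyquinone comes from 2,5-dihydroxy-1,4-benzoquinone and methanol.
- No ring is formed: the only ring, the quinone, is bought intact as 2,5-dihydroxy-1,4-benzoquinone.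

Assumption: the target is achiral (no stereocentre, no stereogenic double bond), so the "single enantiomer" is the compound itself and no stereocontrol is needed; the side chain is n-hexadecyl (16 carbons).

**Step 1**
Reactants: 1 2,5-dihydroxy-1,4-benzoquinone
Product: 2 2,5-dimethoxy-1,4-benzoquinone
Conditions: MeOH, conc. H2SO4 (cat.), rt→reflux, 12 h; filter the yellow solid
Reagents that add atoms: methanol, CO
Why: 1 is a bis-vinylogous carboxylic acid, so acid-catalysed addition–elimination of methanol (vinylogous Fischer esterification) gives the bis-methyl ether, which crystallises out and drives the equilibrium.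

**Step 2**
Reactants: 3 1-hexadecene
Product: 4 2-hexadecyl-1,3,2-benzodioxaborole
Conditions: catecholborane (0.95 equiv), N,N-dimethylacetamide (10 mol%), CH2Cl2, reflux, 4 h; used as the crude solution under Ar
Reagents that add atoms: catecholborane, B1Oc2ccccc2O1
Why: amide-catalysed syn-hydroboration of a terminal alkene places boron on the terminal carbon (anti-Markovnikov hydroboration), and the slight excess of alkene leaves no B–H to reduce the quinone in step 3; no stereocentre forms.

**Step 3**
Reactants: 2 2,5-dimethoxy-1,4-benzoquinone; 4 2-hexadecyl-1,3,2-benzodioxaborole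
Product: 7 3-hexadecyl-2,5-dimethoxy-1,4-benzoquinone, via aryl catecholborate 5 (not isolated), via hydroquinone 6 (not isolated)
Conditions: 4 (1.3 equiv), DMPU (1.3 equiv), dry air by syringe pump, anhydrous CH2Cl2, 0 °C→rt; then MeOH/H2O; then aq. FeCl3 (2.2 equiv), rt
Reagents that add atoms: none
Why: Proposed new method: O2-initiated radical-chain C–H alkylation of a 2,5-dialkoxyquinone by a B-alkylcatecholborane, in which traces of O2 release the n-hexadecyl radical from 4, the radical adds to the unsubstituted C3 of 2 to give a captodatively stabilised (α-methoxy, α-acyl) radical, its oxygen end attacks boron of a second molecule of 4 (SH2, strong B–O bond) and so carries the chain, and the adduct aromatises by prototropy to the O-boryl hydroquinone 5, which is not a radical acceptor and is shielded from redox exchange with 2 so that a second alkylation is blocked, before hydrolysis to 6 and FeCl3 oxidation restore the quinone; the closest known reaction types are the radical 1,4-addition of trialkylboranes to p-benzoquinone and the conjugate addition of B-alkylcatecholboranes to enones, neither shown on a 2,5-dialkoxyquinone; no stereocentre forms.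

**Step 4**
Reactants: 7 3-hexadecyl-2,5-dimethoxy-1,4-benzoquinone
Product: 8 3-hexadecyl-2,5-dihydroxy-1,4-benzoquinone
Conditions: 70% HClO4, conc. HCl, 1,4-dioxane/H2O, rt, 48 h
Reagents that add atoms: water, O
Why: acid-catalysed hydrolysis of the two vinylogous methyl esters by addition–elimination of water at the methoxy-bearing ring carbons (the reverse of step 1, driven by excess water) frees both enols while the alkyl chain and quinone core are untouched.

**Compound list**
1 | 2,5-dihydroxy-1,4-benzoquinone | O=C1C=C(O)C(=O)C=C1O | starting material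
2 | 2,5-dimethoxy-1,4-benzoquinone | COC1=CC(=O)C(OC)=CC1=O | intermediate
3 | 1-hexadecene | CCCCCCCCCCCCCCC=C | starting material
4 | 2-hexadecyl-1,3,2-benzodioxaborole (B-hexadecylcatecholborane) | CCCCCCCCCCCCCCCCB1Oc2ccccc2O1 | intermediate
5 | 2-(3-hexadecyl-4-hydroxy-2,5-dimethoxyphenoxy)-1,3,2-benzodioxaborole | CCCCCCCCCCCCCCCCc1c(O)c(OC)cc(OB2Oc3ccccc3O2)c1OC | intermediate
6 | 3-hexadecyl-2,5-dimethoxybenzene-1,4-diol | CCCCCCCCCCCCCCCCc1c(O)c(OC)cc(O)c1OC | intermediate
7 | 3-hexadecyl-2,5-dimethoxy-1,4-benzoquinone | CCCCCCCCCCCCCCCCC1=C(OC)C(=O)C=C(OC)C1=O | intermediate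
8 | 3-hexadecyl-2,5-dihydroxy-1,4-benzoquinone (CNP0283865.0, achiral) | CCCCCCCCCCCCCCCCC1=C(O)C(=O)C=C(O)C1=O | target

**Totals**
Total step count: 4. Longest linear sequence: 3 steps (1 → 2 → 7 → 8, or 3 → 4 → 7 → 8).

**Steps most likely to fail**

Step 3 (the proposed new step) is the main risk. The chain may be short with a primary alkyl radical and the electron-rich, sparingly soluble quinone 2, and the radical could also attack oxygen or the methoxy-bearing carbon. The fallback uses known chemistry, sets out from 2 and comes back at 7. Reduce 2 with Na2S2O4 (EtOAc/H2O) to 2,5-dimethoxybenzene-1,4-diol F1. Methylate with Me2SO4/K2CO3 in acetone to 1,2,4,5-tetramethoxybenzene F2. Lithiate the position flanked by two methoxy groups with n-BuLi in THF (0 °C→rt) to (2,3,5,6-tetramethoxyphenyl)lithium F3. Alkylate with 1-bromohexadecane to 3-hexadecyl-1,2,4,5-tetramethoxybenzene F4. Oxidise with CAN in MeCN/H2O (oxidative demethylation) to 7.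

Step 2 is the second risk. Hydroboration with catecholborane may be incomplete, and leftover B–H would reduce the quinone in step 3. The fallback sets out from 3 and comes back at 4. Hydroborate 3 with HBBr2·SMe2 (CH2Cl2, reflux) to hexadecyldibromoborane–dimethyl sulfide F5. Hydrolyse to hexadecylboronic acid F6, which can be crystallised free of any B–H species. Condense with catechol (toluene, Dean–Stark) to 4.

Step 4 is the third risk. Acid hydrolysis of the lipophilic bis-ether may be slow or stop at the mono-ether. The fallback sets out from 7 and comes back at 8. Reduce 7 with Na2S2O4 to the hydroquinone 6. Cleave both aryl methyl ethers with BBr3 (CH2Cl2, −78 °C→rt) to 3-hexadecylbenzene-1,2,4,5-tetrol F7. Stir the tetrol in EtOAc under air, which oxidises it to 8.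

**Further compounds**
F1 | step 3 | 2,5-dimethoxybenzene-1,4-diol | COc1cc(O)c(OC)cc1O
F2 | step 3 | 1,2,4,5-tetramethoxybenzene | COc1cc(OC)c(OC)cc1OC
F3 | step 3 | (2,3,5,6-tetramethoxyphenyl)lithium | [Li]c1c(OC)c(OC)cc(OC)c1OC
F4 | step 3 | 3-hexadecyl-1,2,4,5-tetramethoxybenzene | CCCCCCCCCCCCCCCCc1c(OC)c(OC)cc(OC)c1OC
F5 | step 2 | hexadecyldibromoborane–dimethyl sulfide | CCCCCCCCCCCCCCCC[B-](Br)(Br)[S+](C)C
F6 | step 2 | hexadecylboronic acid | CCCCCCCCCCCCCCCCB(O)O
F7 | step 4 | 3-hexadecylbenzene-1,2,4,5-tetrol | CCCCCCCCCCCCCCCCc1c(O)c(O)cc(O)c1O
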